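**Plan**
- Retrosynthesis: a C2'=C3' double bond is put back into the saturated C21 chain and cut by cross-metathesis, leaving a ring-bound allyl group (C1', C2') and 1-eicosene (C3'–C21').
- The aryl C6–C1' bond is then cut (retro-Claisen) to an allyl aryl ether, the O–allyl bond to 2,4-dimethoxyphenol, and the phenol C1–O bond back to the formyl group of 2,4-dimethoxybenzaldehyde.
- Forward: Baeyer–Villiger oxidation/methanolysis, O-allylation, Claisen shift, chain union by cross-metathesis, hydrogenation; no ring is formed.
- Enabling feature: on the benzene ring C6 is the only carbon ortho to the phenolic oxygen that carries hydrogen (C2 bears OMe), so the [3,3] shift can deliver allyl only there; the chain is unbranched and unfunctionalised, so a transient alkene at C2'=C3' can be removed without trace.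
- Stereochemistry: the target has no stereocentre; the only stereo element on the way, the alkene geometry after metathesis, is erased by hydrogenation.

Key step: step 4

Remark: compound 9 is expected as an E-rich mixture of alkene isomers. It is named and drawn as the E isomer and carried forward as the mixture, since step 5 saturates the double bond. Ring atoms are numbered as in the target name (C1 OH, C2 and C4 OMe, C6 chain); chain atoms are C1'–C21' counted from the ring.

**Route**

Step 1
Reactants: 1 2,4-dimethoxybenzaldehyde
Product: 3 2,4-dimethoxyphenol, via 2,4-dimethoxyphenyl formate 2 (not isolated)
Conditions: mCPBA, CH2Cl2, 0 °C to rt; aq. Na2SO3/NaHCO3 wash; then K2CO3 (cat.), MeOH, rt, Ar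
Reagents that add atoms: mCPBA (3-chloroperoxybenzoic acid), OOC(=O)c1cccc(Cl)c1
Why: Baeyer–Villiger oxidation of an electron-rich benzaldehyde (Dakin-type), in which the 2,4-dimethoxyphenyl group migrates in preference to hydride in the peracid adduct to give the aryl formate, which base-catalysed transesterification with methanol cleaves to the phenol.

Step 2
Reactants: 3 2,4-dimethoxyphenol; 4 allyl bromide
Product: 5 1-(allyloxy)-2,4-dimethoxybenzene
Conditions: K2CO3, acetone, reflux, Ar
Reagents that add atoms: none
Why: Williamson ether synthesis, the potassium phenoxide displacing bromide from the unhindered allylic halide by SN2 with O-alkylation favoured in a polar aprotic medium.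

Step 3
Reactants: 5 1-(allyloxy)-2,4-dimethoxybenzene
Product: 7 2-allyl-4,6-dimethoxyphenol, via 6-allyl-2,4-dimethoxycyclohexa-2,4-dien-1-one 6 (not isolated)
Conditions: PhNEt2, 200 °C, Ar
Reagents that add atoms: none
Why: Aromatic Claisen rearrangement, a concerted [3,3]-sigmatropic shift that can end productively only at C6 because the dienone formed there enolises to the phenol, whereas a shift to the methoxy-bearing C2 cannot rearomatise and reverts.

Step 4
Reactants: 7 2-allyl-4,6-dimethoxyphenol; 8 1-eicosene
Product: 9 (E)-2-(heneicos-2-en-1-yl)-4,6-dimethoxyphenol
Conditions: 8 (3 equiv), second-generation Grubbs catalyst RuCl2(=CHPh)(PCy3)(H2IMes) (5 mol%), 1,4-benzoquinone (10 mol%), CH2Cl2, 40 °C, Ar purge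
Reagents that add atoms: none
Why: The ruthenium benzylidene initiates on either terminal alkene, and successive [2+2] cycloaddition/cycloreversion through ruthenacyclobutanes exchanges alkylidene halves, so that the ArCH2CH= unit of 7 and the =CH(CH2)17CH3 unit of 8 are joined as the C2'=C3' bond while the two terminal CH2 groups leave as ethylene, whose escape drives the equilibrium. The closest known reaction type is olefin cross-metathesis of allylarenes, free allylphenols included, with unhindered 1-alkenes under second-generation ruthenium alkylidene catalysis. No ring closes and no stereocentre is created; the new alkene should form mainly as the E isomer under thermodynamic control, and its geometry is erased in step 5. The step needs selectivity for the cross product over the two homodimers and freedom from allyl-to-propenyl isomerisation, which would cost one chain carbon after metathesis. The substrate helps in that both partners are monosubstituted, unhindered alkenes whose homodimers stay metathesis-active and are re-equilibrated towards the cross product by the excess of cheap 8, and the non-polar C20 and C38 hydrocarbons should separate readily from the phenol on silica. Isomerisation is not controlled by the substrate but by the benzoquinone additive, which intercepts ruthenium hydrides, and by the mild temperature.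

Step 5
Reactants: 9 (E)-2-(heneicos-2-en-1-yl)-4,6-dimethoxyphenol
Product: 10 6-n-heneicosyl-2,4-dimethoxyphenol
Conditions: H2 (1 atm), 10% Pd/C, EtOAc, rt
Reagents that add atoms: none
Why: Heterogeneous catalytic hydrogenation, which should saturate the unhindered disubstituted alkene of either geometry at atmospheric pressure while the aryl methyl ethers, the phenol and the arene stay untouched.

**Compound list**
1 | 2,4-dimethoxybenzaldehyde | COc1ccc(C=O)c(OC)c1 | starting material
2 | 2,4-dimethoxyphenyl formate | COc1ccc(OC=O)c(OC)c1 | intermediate
3 | 2,4-dimethoxyphenol | COc1ccc(O)c(OC)c1 | intermediate
4 | allyl bromide (3-bromoprop-1-ene) | C=CCBr | starting material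
5 | 1-(allyloxy)-2,4-dimethoxybenzene | C=CCOc1ccc(OC)cc1OC | intermediate
6 | 6-allyl-2,4-dimethoxycyclohexa-2,4-dien-1-one (racemic, transient) | C=CCC1C=C(OC)C=C(OC)C1=O | intermediate
7 | 2-allyl-4,6-dimethoxyphenol | C=CCc1cc(OC)cc(OC)c1O | intermediate
8 | 1-eicosene | C=CCCCCCCCCCCCCCCCCCC | starting material
9 | (E)-2-(heneicos-2-en-1-yl)-4,6-dimethoxyphenol | CCCCCCCCCCCCCCCCCC/C=C/Cc1cc(OC)cc(OC)c1O | intermediate
10 | 6-n-heneicosyl-2,4-dimethoxyphenol | CCCCCCCCCCCCCCCCCCCCCc1cc(OC)cc(OC)c1O | target

**Step count**
Total: 5 steps. Longest linear sequence: 5 steps (1 to 10).

**Steps most likely to fail**

Step 4 (cross-metathesis). Ruthenium hydride species may walk the allyl double bond into conjugation with the ring, after which metathesis would give a chain one carbon short. The free ortho-hydroxyl may also ligate or protonate the catalyst, the electron-rich phenol may interact with the quinone additive, and material may be diverted statistically into homodimers. The fallback sets out from 7 and keeps the same disconnection on a masked phenol. O-Benzylation (benzyl bromide, K2CO3, DMF, rt) should give 1-allyl-2-(benzyloxy)-3,5-dimethoxybenzene F1. Cross-metathesis of this ether with 8 under the catalyst of step 4, where benzoquinone or acetic acid can be dosed freely, should give (E)-2-(benzyloxy)-1-(heneicos-2-en-1-yl)-3,5-dimethoxybenzene F2. Hydrogen over Pd/C then saturates the alkene and cleaves the benzyl ether in one operation, so the fallback comes back to the route at 10.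

Step 3 (Claisen rearrangement). The electron-rich ether and phenol may degrade or air-oxidise at 200 °C, and the ortho-allylphenol may cyclise onto its own alkene on prolonged heating. The fallback sets out from 3 and bypasses 5 by a low-temperature C-allylation. NaH in toluene should convert 3 into sodium 2,4-dimethoxyphenoxide F3, which stays as a tight ion pair in the non-polar medium. Allyl bromide 4 added to this suspension between rt and 80 °C should alkylate it on carbon at C6, the only hydrogen-bearing ortho position, through the same dienone 6. The fallback comes back to the route at 7; any 5 formed by competing O-allylation is removed by base extraction and can be recycled.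

Step 1 (Baeyer–Villiger oxidation/methanolysis). The peracid may over-oxidise the electron-rich ring or the liberated phenol, and the phenolate may air-oxidise during the basic methanolysis. The fallback sets out from 1 and replaces the two-stage peracid/base sequence by an acid-catalysed Dakin-type oxidation with aqueous H2O2 and catalytic H2SO4 in methanol at rt. Peroxide adds to the protonated carbonyl, the aryl group migrates, and formate 2 is methanolysed in the same acidic medium, so neither a peracid nor a phenolate is present. It comes back to the route at 3 and makes no new compound.

**Further compounds**
F1 | step 4 | 1-allyl-2-(benzyloxy)-3,5-dimethoxybenzene | C=CCc1cc(OC)cc(OC)c1OCc1ccccc1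
F2 | step 4 | (E)-2-(benzyloxy)-1-(heneicos-2-en-1-yl)-3,5-dimethoxybenzene | CCCCCCCCCCCCCCCCCC/C=C/Cc1cc(OC)cc(OC)c1OCc1ccccc1
F3 | step 3 | sodium 2,4-dimethoxyphenoxide | COc1ccc([O-])c(OC)c1.[Na+]
F0 | step 1 | none | none
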